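**Retrosynthetic overview**
- Target ⇐ its 7-O-benzyl ether by hydrogenolysis (last step).
- Ring B of the tetralin (bond C1–C8a, the only ring formed) ⇐ open-chain (2S,3S)-dibenzylbutane-1,4-diol: DDQ dehydrogenates the free guaiacyl phenol to a p-quinone methide, a transient tetrahydrofuran forms, and acid triggers Friedel–Crafts closure by the O-benzyl syringyl ring. C1 is set trans by substrate control.
- C8–C8' bond ⇐ one-electron oxidative heterocoupling of a guaiacyl-propanoyl Evans imide enolate with a syringyl-propanoate ester enolate, the enolate counterpart of the 8–8' radical coupling. C8 is set by the auxiliary.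
- Coupling partners ⇐ dihydroferulic acid, dihydrosinapic acid and (R)-4-benzyl-2-oxazolidinone.

Assumption: the two 3-arylpropanoic acids 1 and 3 are bought as catalogue compounds.

**Route**

Step 1
Reactants: 1 3-(4-hydroxy-3,5-dimethoxyphenyl)propanoic acid
Product: 2 benzyl 3-[4-(benzyloxy)-3,5-dimethoxyphenyl]propanoate
Conditions: BnBr (2.3 equiv), K2CO3 (3 equiv), DMF, 60 °C
Reagents that add atoms: benzyl bromide, BrCc1ccccc1
Why: Double Williamson-type SN2 alkylation of the phenoxide and the carboxylate gives the ether and the ester in one operation; no stereocentre is involved.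

Step 2
Reactants: 3 3-(4-hydroxy-3-methoxyphenyl)propanoic acid
Product: 5 3-[4-(tert-butyldimethylsilyloxy)-3-methoxyphenyl]propanoic acid, via bis-silylated ester 4 (not isolated)
Conditions: TBSCl (2.3 equiv), imidazole, DMF, rt; then AcOH/THF/H2O, rt
Reagents that add atoms: tert-butyldimethylsilyl chloride, CC(C)(C)[Si](C)(C)Cl
Why: Imidazole-promoted silylation caps phenol and acid, and the labile silyl ester is then hydrolysed selectively by aqueous acetic acid, which leaves the aryl silyl ether intact.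

Step 3
Reactants: 5 3-[4-(tert-butyldimethylsilyloxy)-3-methoxyphenyl]propanoic acid; 6 (R)-4-benzyl-1,3-oxazolidin-2-one
Product: 8 (4R)-4-benzyl-3-{3-[4-(tert-butyldimethylsilyloxy)-3-methoxyphenyl]propanoyl}-1,3-oxazolidin-2-one, via mixed pivalic anhydride 7 (not isolated)
Conditions: PivCl, Et3N, THF, −20 °C; then 6, LiCl, rt
Reagents that add atoms: none
Why: N-acylation of the Evans auxiliary through the mixed pivalic anhydride with LiCl activation is a standard, non-epimerising loading, and the auxiliary stereocentre is untouched.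

Step 4
Reactants: 8 (4R)-4-benzyl-3-{3-[4-(tert-butyldimethylsilyloxy)-3-methoxyphenyl]propanoyl}-1,3-oxazolidin-2-one; 2 benzyl 3-[4-(benzyloxy)-3,5-dimethoxyphenyl]propanoate (1.3 equiv)
Product: 11 benzyl (2S,3S)-2-[4-(benzyloxy)-3,5-dimethoxybenzyl]-4-[(4R)-4-benzyl-2-oxo-1,3-oxazolidin-3-yl]-3-[4-(tert-butyldimethylsilyloxy)-3-methoxybenzyl]-4-oxobutanoate, via imide lithium enolate 9 (not isolated), via ester lithium enolate 10 (not isolated)
Conditions: LiN(iPr)2 (2.4 equiv), THF, −78 °C; then Fe(acac)3 (2.4 equiv), −78 °C → rt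
Reagents that add atoms: none
Why: This is an oxidative enolate heterocoupling in which trivalent iron oxidises the enolate pair by single-electron transfer and the imide/ester pairing favours cross- over homocoupling; the chelated Z-imide enolate reacts on the face anti to the auxiliary benzyl group, which sets the imide-bearing carbon as S, while the ester-bearing carbon forms mainly in the (S,S) arrangement with only modest selectivity, so the minor diastereomers are removed by chromatography while the auxiliary is still attached.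

Step 5
Reactants: 11 benzyl (2S,3S)-2-[4-(benzyloxy)-3,5-dimethoxybenzyl]-4-[(4R)-4-benzyl-2-oxo-1,3-oxazolidin-3-yl]-3-[4-(tert-butyldimethylsilyloxy)-3-methoxybenzyl]-4-oxobutanoate
Product: 13 (2S,3S)-2-[4-(benzyloxy)-3,5-dimethoxybenzyl]-3-(4-hydroxy-3-methoxybenzyl)butane-1,4-diol, via silyl ether diol 12 (not isolated)
Conditions: LiBH4, MeOH (2 equiv), THF, 0 °C → rt; then 2 M NaOH aq, MeOH, rt
Reagents that add atoms: none
Why: Borohydride reduction converts the N-acyloxazolidinone and the benzyl ester into primary alcohols and releases the auxiliary without touching the two stereocentres, and hydroxide then cleaves only the aryl silyl ether (phenoxide leaving group) while the benzyl ether is inert.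

Step 6
Reactants: 13 (2S,3S)-2-[4-(benzyloxy)-3,5-dimethoxybenzyl]-3-(4-hydroxy-3-methoxybenzyl)butane-1,4-diol
Product: 16 [(1R,2S,3S)-7-(benzyloxy)-1-(4-hydroxy-3-methoxyphenyl)-6,8-dimethoxy-1,2,3,4-tetrahydronaphthalene-2,3-diyl]dimethanol, via quinone methide 14 (not isolated), via tetrahydrofuran lignan 15 (not isolated)
Conditions: DDQ (1.05 equiv), CH2Cl2, 0 °C; then TFA (10 equiv), 0 °C → rt; NaHCO3 aq/MeOH work-up
Reagents that add atoms: none
Why: Under neutral conditions DDQ dehydrogenates only the free para-alkylphenol to the p-quinone methide, which the C9' hydroxyl traps reversibly (oxa-Michael) as a tetrahydrofuran, and TFA then re-ionises this ether so that the syringyl ring (attacking carbon ortho and para to its two methoxy groups) closes ring B by intramolecular Friedel–Crafts alkylation through a chair-like transition state with all three substituents pseudo-equatorial, which sets C1 as R (1,2-trans, 2,3-trans).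

Step 7
Reactants: 16 [(1R,2S,3S)-7-(benzyloxy)-1-(4-hydroxy-3-methoxyphenyl)-6,8-dimethoxy-1,2,3,4-tetrahydronaphthalene-2,3-diyl]dimethanol
Product: 17 [(1R,2S,3S)-7-hydroxy-1-(4-hydroxy-3-methoxyphenyl)-6,8-dimethoxy-1,2,3,4-tetrahydronaphthalene-2,3-diyl]dimethanol
Conditions: H2 (1 atm), Pd/C (10 wt%), MeOH/EtOAc, rt
Reagents that add atoms: none
Why: Catalytic hydrogenolysis cleaves the aryl benzyl ether; the molecule has no other reducible group and no benzylic C–O bond, so the three stereocentres are untouched.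

**Compound list**
1 | 3-(4-hydroxy-3,5-dimethoxyphenyl)propanoic acid (dihydrosinapic acid) | COc1cc(CCC(=O)O)cc(OC)c1O | starting material
2 | benzyl 3-[4-(benzyloxy)-3,5-dimethoxyphenyl]propanoate | COc1cc(CCC(=O)OCc2ccccc2)cc(OC)c1OCc1ccccc1 | intermediate
3 | 3-(4-hydroxy-3-methoxyphenyl)propanoic acid (dihydroferulic acid) | COc1cc(CCC(=O)O)ccc1O | starting material
4 | tert-butyldimethylsilyl 3-[4-(tert-butyldimethylsilyloxy)-3-methoxyphenyl]propanoate | COc1cc(CCC(=O)O[Si](C)(C)C(C)(C)C)ccc1O[Si](C)(C)C(C)(C)C | intermediate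
5 | 3-[4-(tert-butyldimethylsilyloxy)-3-methoxyphenyl]propanoic acid | COc1cc(CCC(=O)O)ccc1O[Si](C)(C)C(C)(C)C | intermediate
6 | (R)-4-benzyl-1,3-oxazolidin-2-one | O=C1N[C@H](Cc2ccccc2)CO1 | starting material
7 | 3-[4-(tert-butyldimethylsilyloxy)-3-methoxyphenyl]propanoic pivalic anhydride | COc1cc(CCC(=O)OC(=O)C(C)(C)C)ccc1O[Si](C)(C)C(C)(C)C | intermediate
8 | (4R)-4-benzyl-3-{3-[4-(tert-butyldimethylsilyloxy)-3-methoxyphenyl]propanoyl}-1,3-oxazolidin-2-one | COc1cc(CCC(=O)N2[C@H](Cc3ccccc3)COC2=O)ccc1O[Si](C)(C)C(C)(C)C | intermediate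
9 | lithium (Z)-enolate of imide 8 | COc1cc(C/C=C(\O[Li])N2[C@H](Cc3ccccc3)COC2=O)ccc1O[Si](C)(C)C(C)(C)C | intermediate
10 | lithium enolate of ester 2 (double-bond geometry not defined) | COc1cc(CC=C(O[Li])OCc2ccccc2)cc(OC)c1OCc1ccccc1 | intermediate
11 | benzyl (2S,3S)-2-[4-(benzyloxy)-3,5-dimethoxybenzyl]-4-[(4R)-4-benzyl-2-oxo-1,3-oxazolidin-3-yl]-3-[4-(tert-butyldimethylsilyloxy)-3-methoxybenzyl]-4-oxobutanoate | COc1cc(C[C@H](C(=O)OCc2ccccc2)[C@@H](C(=O)N2[C@H](Cc3ccccc3)COC2=O)Cc2ccc(O[Si](C)(C)C(C)(C)C)c(OC)c2)cc(OC)c1OCc1ccccc1 | intermediate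
12 | (2S,3S)-2-[4-(benzyloxy)-3,5-dimethoxybenzyl]-3-[4-(tert-butyldimethylsilyloxy)-3-methoxybenzyl]butane-1,4-diol | COc1cc(C[C@H](CO)[C@@H](CO)Cc2ccc(O[Si](C)(C)C(C)(C)C)c(OC)c2)cc(OC)c1OCc1ccccc1 | intermediate
13 | (2S,3S)-2-[4-(benzyloxy)-3,5-dimethoxybenzyl]-3-(4-hydroxy-3-methoxybenzyl)butane-1,4-diol | COc1cc(C[C@H](CO)[C@@H](CO)Cc2ccc(O)c(OC)c2)cc(OC)c1OCc1ccccc1 | intermediate
14 | 4-{(2S,3S)-4-[4-(benzyloxy)-3,5-dimethoxyphenyl]-2,3-bis(hydroxymethyl)butylidene}-2-methoxycyclohexa-2,5-dien-1-one (p-quinone methide, exocyclic alkene geometry not defined) | COC1=CC(=C[C@H](CO)[C@@H](CO)Cc2cc(OC)c(OCc3ccccc3)c(OC)c2)C=CC1=O | intermediate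
15 | 4-{(3S,4S)-4-[4-(benzyloxy)-3,5-dimethoxybenzyl]-3-(hydroxymethyl)tetrahydrofuran-2-yl}-2-methoxyphenol (both C2 epimers) | COc1cc(C[C@@H]2COC(c3ccc(O)c(OC)c3)[C@@H]2CO)cc(OC)c1OCc1ccccc1 | intermediate
16 | [(1R,2S,3S)-7-(benzyloxy)-1-(4-hydroxy-3-methoxyphenyl)-6,8-dimethoxy-1,2,3,4-tetrahydronaphthalene-2,3-diyl]dimethanol | COc1cc([C@@H]2c3c(cc(OC)c(OCc4ccccc4)c3OC)C[C@H](CO)[C@H]2CO)ccc1O | intermediate
17 | [(1R,2S,3S)-7-hydroxy-1-(4-hydroxy-3-methoxyphenyl)-6,8-dimethoxy-1,2,3,4-tetrahydronaphthalene-2,3-diyl]dimethanol | COc1cc([C@@H]2c3c(cc(OC)c(O)c3OC)C[C@H](CO)[C@H]2CO)ccc1O | target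

**Step count and risks**
Total steps: 7. Longest linear sequence: 6 (steps 2, 3, 4, 5, 6, 7, from 3).

Most likely to fail:

- **Step 4** (modest heterocoupling yield and weak control at the ester-bearing carbon). The fallback builds the C8–C8' bond by two stepwise enolate alkylations, setting out from 8 and coming back at 12.
  - The sodium enolate of 8 (NaN(SiMe3)2, THF, −78 °C) is alkylated with tert-butyl bromoacetate anti to the auxiliary benzyl group to give the (S)-succinate imide F1.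
  - LiBH4/MeOH reduces only the imide to the hydroxy tert-butyl ester F2, which lactonises with catalytic TsOH in warm toluene to the (S)-β-arylmethyl butyrolactone F3.
  - In parallel, commercial 4-(benzyloxy)-3,5-dimethoxybenzaldehyde is reduced (NaBH4, MeOH) to the benzylic alcohol F4 and converted (PBr3, Et2O, 0 °C) into the benzylic bromide F5.
  - The lithium enolate of F3 (LiN(SiMe3)2, THF, −78 °C) is alkylated with F5 trans to the neighbouring substituent to give the (3S,4S)-trans-dibenzylbutyrolactone F6.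
  - LiAlH4 in THF opens F6 to 12, which is desilylated with NaOH as in step 5.

- **Step 6** (over-oxidation of the product by DDQ, interference from the free hydroxyl groups, partial trifluoroacetylation). The fallback closes ring B before the reduction, setting out from 11 and coming back at 16.
  - TBAF/AcOH in THF frees the guaiacyl phenol to give the phenolic succinate F7.
  - DDQ in CH2Cl2 followed by TFA cyclises F7 at the carbonyl oxidation level, where no hydroxyl group can intercept the quinone methide, to the 1,2-trans-2,3-trans aryltetralin imide ester F8.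
  - LiBH4/MeOH then reduces both acyl groups to give 16.

- **Step 5** (endocyclic opening of the oxazolidinone or stalled reduction at the hindered α-branched imide). The fallback removes the auxiliary hydrolytically before any hydride is used, setting out from 11 and coming back at 12.
  - LiOH/H2O2 in THF/H2O at 0 °C cleaves the imide to the succinic acid monobenzyl ester F9.
  - LiAlH4 in THF reduces acid and ester to 12, which is desilylated with NaOH as in step 5.

**Further compounds**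
F1 | step 4 | tert-butyl (3S)-4-[(4R)-4-benzyl-2-oxo-1,3-oxazolidin-3-yl]-3-[4-(tert-butyldimethylsilyloxy)-3-methoxybenzyl]-4-oxobutanoate | CC(C)(C)OC(=O)C[C@H](Cc1ccc(O[Si](C)(C)C(C)(C)C)c(OC)c1)C(=O)N1[C@H](Cc2ccccc2)COC1=O
F2 | step 4 | tert-butyl (3S)-3-[4-(tert-butyldimethylsilyloxy)-3-methoxybenzyl]-4-hydroxybutanoate | CC(C)(C)OC(=O)C[C@H](Cc1ccc(O[Si](C)(C)C(C)(C)C)c(OC)c1)CO
F3 | step 4 | (4S)-4-[4-(tert-butyldimethylsilyloxy)-3-methoxybenzyl]dihydrofuran-2(3H)-one | O=C1C[C@H](Cc2ccc(O[Si](C)(C)C(C)(C)C)c(OC)c2)CO1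
F4 | step 4 | [4-(benzyloxy)-3,5-dimethoxyphenyl]methanol | COc1cc(CO)cc(OC)c1OCc1ccccc1
F5 | step 4 | 2-(benzyloxy)-5-(bromomethyl)-1,3-dimethoxybenzene | COc1cc(CBr)cc(OC)c1OCc1ccccc1
F6 | step 4 | (3S,4S)-3-[4-(benzyloxy)-3,5-dimethoxybenzyl]-4-[4-(tert-butyldimethylsilyloxy)-3-methoxybenzyl]dihydrofuran-2(3H)-one | COc1cc(C[C@@H]2C(=O)OC[C@H]2Cc2ccc(O[Si](C)(C)C(C)(C)C)c(OC)c2)cc(OC)c1OCc1ccccc1
F7 | step 6 | benzyl (2S,3S)-2-[4-(benzyloxy)-3,5-dimethoxybenzyl]-4-[(4R)-4-benzyl-2-oxo-1,3-oxazolidin-3-yl]-3-(4-hydroxy-3-methoxybenzyl)-4-oxobutanoate | COc1cc(C[C@H](C(=O)OCc2ccccc2)[C@@H](C(=O)N2[C@H](Cc3ccccc3)COC2=O)Cc2ccc(O)c(OC)c2)cc(OC)c1OCc1ccccc1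
F8 | step 6 | benzyl (2S,3S,4R)-6-(benzyloxy)-3-[(4R)-4-benzyl-2-oxo-1,3-oxazolidine-3-carbonyl]-4-(4-hydroxy-3-methoxyphenyl)-5,7-dimethoxy-1,2,3,4-tetrahydronaphthalene-2-carboxylate | COc1cc([C@@H]2c3c(cc(OC)c(OCc4ccccc4)c3OC)C[C@H](C(=O)OCc3ccccc3)[C@H]2C(=O)N2[C@H](Cc3ccccc3)COC2=O)ccc1O
F9 | step 5 | (2S,3S)-4-(benzyloxy)-3-[4-(benzyloxy)-3,5-dimethoxybenzyl]-2-[4-(tert-butyldimethylsilyloxy)-3-methoxybenzyl]-4-oxobutanoic acid | COc1cc(C[C@H](C(=O)OCc2ccccc2)[C@@H](C(=O)O)Cc2ccc(O[Si](C)(C)C(C)(C)C)c(OC)c2)cc(OC)c1OCc1ccccc1
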